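The bench chemist charged a racemate of left-handed and right-handed substrate with partner, protic impurity and single-handed free catalyst, and I read the runs.

| flask | left-handed substrate | right-handed substrate | partner | protic impurity | free catalyst | remark |
|---|---|---|---|---|---|---|
| theta | 0.10 M | 0.10 M | 1.5 equiv | 0.020 M | 0.2 mol% | run made earlier |
| delta | 0.10 M | 0.10 M | 2.2 equiv | 0.020 M | 0.2 mol% | run made earlier |
| alpha | 0.20 M | 0.20 M | 3 equiv | 0.020 M | 0.2 mol% | run made earlier |
| flask | 0.10 M | 0.10 M | 3.00 equiv | 0.0200 M | 0.2 mol% |  |

| run | time / d | left-handed product / % |
|---|---|---|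
| theta | 2.00 | 1.9 |
| theta | 6.00 | 6.3 |
| theta | 12.0 | 12.1 |
| theta | 15.0 | 13.1 |
| theta | 25.0 | 19.2 |
| delta | 2.08 | 4.0 |
| delta | 4.00 | 5.9 |
| delta | 6.00 | 8.8 |
| delta | 12.0 | 16.6 |
| delta | 25.0 | 25.0 |
| alpha | 5.00 | 23.8 |
| alpha | 10.0 | 33.7 |
| alpha | 15.0 | 39.7 |
| alpha | 20.0 | 45.1 |
| alpha | 25.0 | 46.2 |

(each reading ± 1 percentage point)

1. factor on the rate of making left-handed product when 5.0% of the left-handed substrate and right-handed substrate together are converted if partner is charged twice over
2. factor on the rate when 5.0% of the left-handed substrate and right-handed substrate together are converted if free catalyst is charged at 0.04 mol% instead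

- free catalyst is single-handed; left-handed substrate and right-handed substrate are mirror images of each other, charged as a racemate, each of them at the stated concentration
- what was read earlier has a scatter of 1 percentage point, one standard deviation

Left-handed substrate was half of the charge, so I worked with its fraction left, one minus the doubled reading. I took as its clock the logarithm of one over that fraction, per day, a pseudo-first-order constant. At a fixed conversion I took the fraction left as fixed, and so the factor on the rate as the factor on the clock.

Theta's last reading gave 0.0194 d⁻¹ and delta's gave 0.0277 d⁻¹. Partner rose by 1.47 and the clock by 1.43, so I read an order of 0.935 and expected a factor of 1.91 for doubled partner. Scaling delta's clock by equivalents gave the flask clock, 0.0378 d⁻¹.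

But catalyst concentration moved in alpha, where the same loading stood on more substrate than in delta. Alpha read 23.8% at 5.00 d and delta 25.0% at 25.0 d, so the two clocks covered a like fraction left, and alpha's was 0.129 d⁻¹. After dividing out partner concentration, up 2.73, a factor of 1.71 remained, with catalyst concentration up 2.00. I read an order of 0.773 and a ratio of 0.288 for the smaller catalyst charge, though substrate concentration rose with the catalyst in that comparison.

The forecast said 2 and 0.44, the second on the ground that “catalyst order seems about one half, suggesting a dimer-type reservoir”. It stood above my ratio.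

The flask gave 1.96 and 0.307, a ratio lower than the forecast's.

    free catalyst + left-handed substrate ⇌ catalyst intermediate A (K = 8.80 M⁻¹, k = 0.161 M⁻¹ s⁻¹)
    free catalyst + right-handed substrate ⇌ catalyst intermediate B (K = 6.10 M⁻¹, k = 0.445 M⁻¹ s⁻¹)
    partner + catalyst intermediate A → free catalyst + left-handed product (k = 0.00600 M⁻¹ s⁻¹)
    partner + catalyst intermediate B → free catalyst + right-handed product (k = 0.00294 M⁻¹ s⁻¹)
    2 free catalyst ⇌ resting dimer (K = 27800 M⁻¹, k = 1.98 M⁻¹ s⁻¹)
    partner + protic impurity → quenched reagent (k = 3.82 × 10⁻⁴ M⁻¹ s⁻¹)

By 2.00 d the flask had spent its protic impurity on partner, with 0% of it left and quenched reagent at 0.0200 M, while the catalyst stood 50.6% as resting dimer, its resting state. Partner went on turning catalyst intermediate A and catalyst intermediate B into left-handed product and right-handed product, and at 20.0 d the flask clock of 0.0378 d⁻¹ reckoned 47.0% of the left-handed substrate left, where the flask held 42%.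

The data are simulated for substances that don't exist, and the scatter is random.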